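## Retrosynthetic overview

1. Diacid 14 comes from its dimethyl ester 13 by saponification (last step).
2. 13 comes from a one-flask double olefination of the C5 linchpin 9 (aldehyde plus α-phosphono ester, made from trimethyl phosphonoacetate and acrolein): Wittig with diol ylide 6 gives the inner (E)-enoate, Horner–Wadsworth–Emmons (HWE) with aldehyde 11 gives the outer one.
3. Ylide 6 comes from C-alkylation of ester phosphorane 3 with epoxy bromide 2 and oxirane hydrolysis; 2 comes from Shi epoxidation of achiral bromide 1, which sets the only stereocentre in the first step.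
4. Aldehyde 11 comes from the furan–chain C–C bond, made by amine-catalysed conjugate addition of a 3-furyl trifluoroborate to acrolein (proposed new step).
5. Rings: none is built. The furan is bought intact in 10; the only ring made is the oxirane of 2 (step 1), opened in step 2.

Assumption: both trisubstituted alkenes are E and the carbinol centre is R, exactly as the SMILES encodes; potassium trifluoro(furan-3-yl)borate 10 is taken as a catalogue reagent.

## Route

Step 1
Reactants: 1 5-bromo-2-methylpent-2-ene
Product: 2 (R)-3-(2-bromoethyl)-2,2-dimethyloxirane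
Conditions: D-fructose-derived Shi ketone (1,2:4,5-di-O-isopropylidene-β-D-erythro-2,3-hexodiulo-2,6-pyranose, 30 mol%), KHSO5 (as 2KHSO5·KHSO4·K2SO4, 1.4 equiv), K2CO3 (5.8 equiv), Bu4NHSO4 (4 mol%), MeCN/CH2(OMe)2 1:2, aq. Na2B4O7 buffer, pH 10.5, −5 to 0 °C, 2 h
Reagents that add atoms: potassium peroxymonosulfate, [K+].[O-]S(=O)(=O)OO
Why: Shi epoxidation: the chiral dioxirane formed from the ketone transfers oxygen through a spiro transition state to the olefin face that makes the CH carbon (R), the sense this ketone shows for trisubstituted olefins (about 90% ee expected), while the alkyl bromide and the base-stable oxirane survive pH 10.5.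

Step 2
Reactants: 2 (R)-3-(2-bromoethyl)-2,2-dimethyloxirane; 3 methyl 2-(triphenylphosphoranylidene)acetate
Product: 6 methyl (5R)-5,6-dihydroxy-6-methyl-2-(triphenylphosphoranylidene)heptanoate, via epoxy phosphonium bromide 4 (not isolated), via dihydroxy phosphonium bromide 5 (not isolated)
Conditions: 2 (1.15 equiv), Bu4NI (10 mol%), MeCN, 80 °C, 36 h; then THF/H2O, HClO4 (5 mol%), rt, 3 h; then 1 M NaOH, CH2Cl2, 0 °C
Reagents that add atoms: water, O
Why: SN2 C-alkylation of the stabilised ylide by the primary bromide (the α-alkyl salt is a weaker acid than protonated 3, so transylidation does not stall it), then acid-catalysed oxirane hydrolysis in which water attacks the tertiary carbon so the C–O bond of the stereocentre is never broken and (R) is retained, then deprotonation of the phosphonium salt to the ylide.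

Step 3
Reactants: 7 trimethyl phosphonoacetate; 8 acrolein
Product: 9 methyl 2-(dimethoxyphosphoryl)-5-oxopentanoate
Conditions: NaOMe (10 mol%), MeOH, −20 to 0 °C, 8 added slowly to 7 (1.5 equiv); AcOH quench
Reagents that add atoms: none
Why: Base-catalysed Michael addition of the soft phosphonoacetate carbanion to acrolein; 1,2-addition is reversible and any olefination event consumes the catalytic base, so the conjugate adduct accumulates (its phosphonate carbon is a labile, unassigned centre that disappears in step 5).

Step 4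
Reactants: 10 potassium trifluoro(furan-3-yl)borate; 8 acrolein
Product: 11 3-(furan-3-yl)propanal
Conditions: morpholinium trifluoroacetate (20 mol%), aq. HF (48%, 1.0 equiv), 10 (1.5 equiv), MeOCH2CH2OMe, −20 °C, 16 h, polypropylene flask
Reagents that add atoms: none
Why: Proposed new method: the secondary ammonium salt condenses with 8 to an unsaturated iminium ion whose β-carbon is attacked by the boron-bearing C3 of 10 (the borate makes the ipso carbon the most nucleophilic ring position, so the furan reacts at C3 and not at its normally favoured C2/C5), fluoride from HF removes BF3 as KBF4 to rearomatise, and hydrolysis of the enamine releases 11 and the amine; the closest known reaction type is the amine-catalysed Friedel–Crafts-type conjugate addition of heteroaryl- and vinyl-trifluoroborates to β-substituted enals, which to my knowledge has not been reported for a 3-furyl borate with unsubstituted, polymerisation-prone acrolein.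

Step 5
Reactants: 6 methyl (5R)-5,6-dihydroxy-6-methyl-2-(triphenylphosphoranylidene)heptanoate; 9 methyl 2-(dimethoxyphosphoryl)-5-oxopentanoate; 11 3-(furan-3-yl)propanal
Product: 13 dimethyl (2E,6E)-2-[(3R)-3,4-dihydroxy-4-methylpentyl]-6-[3-(furan-3-yl)propylidene]hept-2-enedioate, via phosphonate enoate 12 (not isolated)
Conditions: 6 + 9 (1:1), MeCN, 60 °C, 12 h; then 0 °C, LiCl (3 equiv), 11 (1.4 equiv), DBU (2.5 equiv), to rt, 16 h; silica chromatography
Reagents that add atoms: none
Why: Wittig olefination of the aldehyde of 9 by the α-branched stabilised ylide gives the (E)-enoate (the ylide is far too weak a base to touch the phosphonate C–H), and the untouched phosphonate then undergoes a Masamune–Roush Horner–Wadsworth–Emmons reaction with 11 under lithium-chelated, equilibrating conditions that favour the (E)-2-alkyl-2-enoate (about 9:1 expected, minor isomer removed on silica); no stereocentre is formed and the carbinol centre is untouched.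

Step 6
Reactants: 13 dimethyl (2E,6E)-2-[(3R)-3,4-dihydroxy-4-methylpentyl]-6-[3-(furan-3-yl)propylidene]hept-2-enedioate
Product: 14 (2E,6E)-2-[(3R)-3,4-dihydroxy-4-methylpentyl]-6-[3-(furan-3-yl)propylidene]hept-2-enedioic acid
Conditions: LiOH·H2O (6 equiv), THF/MeOH/H2O 3:1:1, 45 °C, 16 h; then 1 M HCl to pH 3–4, 0 °C, EtOAc
Reagents that add atoms: lithium hydroxide, [Li+].[OH-]
Why: Saponification (acyl–oxygen cleavage) of both hindered conjugated methyl esters, and of any δ-lactone formed between the secondary hydroxyl and its neighbouring ester, leaves the furan, both alkenes and the carbinol centre untouched, and cold, brief acidification gives the open diol diacid.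

## Compound list

1 | 5-bromo-2-methylpent-2-ene | CC(C)=CCCBr | starting material
2 | (R)-3-(2-bromoethyl)-2,2-dimethyloxirane | CC1(C)O[C@@H]1CCBr | intermediate
3 | methyl 2-(triphenylphosphoranylidene)acetate | COC(=O)C=P(c1ccccc1)(c1ccccc1)c1ccccc1 | starting material
4 | {4-[(2R)-3,3-dimethyloxiran-2-yl]-1-methoxy-1-oxobutan-2-yl}triphenylphosphonium bromide (phosphonium carbon unassigned) | CC1(C)O[C@@H]1CCC(C(=O)OC)[P+](c1ccccc1)(c1ccccc1)c1ccccc1.[Br-] | intermediate
5 | [(5R)-5,6-dihydroxy-1-methoxy-6-methyl-1-oxoheptan-2-yl]triphenylphosphonium bromide (phosphonium carbon unassigned) | CC(C)(O)[C@H](O)CCC(C(=O)OC)[P+](c1ccccc1)(c1ccccc1)c1ccccc1.[Br-] | intermediate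
6 | methyl (5R)-5,6-dihydroxy-6-methyl-2-(triphenylphosphoranylidene)heptanoate | CC(C)(O)[C@H](O)CCC(C(=O)OC)=P(c1ccccc1)(c1ccccc1)c1ccccc1 | intermediate
7 | trimethyl phosphonoacetate | COC(=O)CP(=O)(OC)OC | starting material
8 | acrolein | C=CC=O | starting material
9 | methyl 2-(dimethoxyphosphoryl)-5-oxopentanoate (racemic, labile centre) | COC(=O)C(CCC=O)P(=O)(OC)OC | intermediate
10 | potassium trifluoro(furan-3-yl)borate | [K+].F[B-](F)(F)c1ccoc1 | starting material
11 | 3-(furan-3-yl)propanal | O=CCCc1ccoc1 | intermediate
12 | dimethyl (2E)-2-[(3R)-3,4-dihydroxy-4-methylpentyl]-6-(dimethoxyphosphoryl)hept-2-enedioate (phosphonate carbon unassigned) | CC(C)(O)[C@H](O)CC/C(=C\CCC(C(=O)OC)P(=O)(OC)OC)C(=O)OC | intermediate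
13 | dimethyl (2E,6E)-2-[(3R)-3,4-dihydroxy-4-methylpentyl]-6-[3-(furan-3-yl)propylidene]hept-2-enedioate | CC(C)(O)[C@H](O)CC/C(=C\CC/C(=C\CCc1ccoc1)C(=O)OC)C(=O)OC | intermediate
14 | (2E,6E)-2-[(3R)-3,4-dihydroxy-4-methylpentyl]-6-[3-(furan-3-yl)propylidene]hept-2-enedioic acid | CC(C)(O)[C@H](O)CC/C(=C\CC/C(=C\CCc1ccoc1)C(=O)O)C(=O)O | target

## Step count and risks

Total steps: 6. Longest linear sequence: 4 (steps 1, 2, 5, 6; from 1 to 14).

The three steps most likely to fail:

**Step 4 (proposed new step).** Risks are a second Friedel–Crafts alkylation of 11 at its free α-positions, oligomerisation of acrolein, and protodeboronation of 10. The fallback uses known chemistry, sets out from acrolein 8 and comes back at 11. Acrolein 8 is acetalised with ethane-1,2-diol (TsOH cat.) to 2-vinyl-1,3-dioxolane F1 (also a catalogue compound). Hydroboration with 9-borabicyclo[3.3.1]nonane in THF gives 9-[2-(1,3-dioxolan-2-yl)ethyl]-9-borabicyclo[3.3.1]nonane F2, which is not isolated. A B-alkyl Suzuki–Miyaura coupling of this borane with commercial 3-bromofuran (PdCl2(dppf) 3 mol%, aq. NaOH, THF, 60 °C) gives 2-[2-(furan-3-yl)ethyl]-1,3-dioxolane F3. Mild hydrolysis (pyridinium tosylate, acetone/H2O, 50 °C) releases 11, which enters step 5 unchanged.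

**Step 5 (one-flask Wittig then HWE).** Risks are a poor E/Z ratio in the HWE half with the α-branched phosphonate, base-induced aldol loss of 11, and partial δ-lactonisation (harmless, it converges in step 6). The fallback makes both alkenes by E-selective Wittig reactions; it sets out from 3 and 11 and comes back at 13. Ylide 3 is alkylated with commercial 2-(2-bromoethyl)-1,3-dioxolane (MeCN, 80 °C) to [4-(1,3-dioxolan-2-yl)-1-methoxy-1-oxobutan-2-yl]triphenylphosphonium bromide F4. Aqueous NaOH converts this salt to methyl 4-(1,3-dioxolan-2-yl)-2-(triphenylphosphoranylidene)butanoate F5. Wittig reaction of this ylide with 11 (toluene, 80 °C) gives methyl (2E)-2-[2-(1,3-dioxolan-2-yl)ethyl]-5-(furan-3-yl)pent-2-enoate F6. Acetal hydrolysis (1 M HCl/THF, rt) gives methyl (2E)-5-(furan-3-yl)-2-(3-oxopropyl)pent-2-enoate F7, and a second Wittig reaction of this aldehyde with 6 (MeCN, 60 °C) gives 13.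

**Step 2 (ylide alkylation with the epoxy bromide).** Risks are slow SN2 of a neutral ylide on an unactivated bromide and halide opening of the oxirane during the long heating. The fallback postpones the asymmetric epoxidation until after the Wittig union, so no oxirane has to survive the alkylation; it sets out from 1 and 3 and comes back at 12. Ylide 3 is alkylated with 1 under forcing conditions (neat, 100 °C) to (1-methoxy-6-methyl-1-oxohept-5-en-2-yl)triphenylphosphonium bromide F8. Aqueous NaOH gives methyl 6-methyl-2-(triphenylphosphoranylidene)hept-5-enoate F9. Wittig reaction with 9 gives dimethyl (2E)-6-(dimethoxyphosphoryl)-2-(4-methylpent-3-en-1-yl)hept-2-enedioate F10. Shi epoxidation under the step 1 conditions attacks only the electron-rich trisubstituted olefin and gives dimethyl (2E)-6-(dimethoxyphosphoryl)-2-{2-[(2R)-3,3-dimethyloxiran-2-yl]ethyl}hept-2-enedioate F11. HClO4-catalysed hydrolysis (THF/H2O) gives 12, which is isolated here and taken through the second stage of step 5.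

## Further compounds

F1 | step 4 | 2-vinyl-1,3-dioxolane | C=CC1OCCO1
F2 | step 4 | 9-[2-(1,3-dioxolan-2-yl)ethyl]-9-borabicyclo[3.3.1]nonane | O1CCOC1CCB1C2CCCC1CCC2
F3 | step 4 | 2-[2-(furan-3-yl)ethyl]-1,3-dioxolane | O1CCOC1CCc1ccoc1
F4 | step 5 | [4-(1,3-dioxolan-2-yl)-1-methoxy-1-oxobutan-2-yl]triphenylphosphonium bromide | COC(=O)C(CCC1OCCO1)[P+](c1ccccc1)(c1ccccc1)c1ccccc1.[Br-]
F5 | step 5 | methyl 4-(1,3-dioxolan-2-yl)-2-(triphenylphosphoranylidene)butanoate | COC(=O)C(CCC1OCCO1)=P(c1ccccc1)(c1ccccc1)c1ccccc1
F6 | step 5 | methyl (2E)-2-[2-(1,3-dioxolan-2-yl)ethyl]-5-(furan-3-yl)pent-2-enoate | O1CCOC1CC/C(=C\CCc1ccoc1)C(=O)OC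
F7 | step 5 | methyl (2E)-5-(furan-3-yl)-2-(3-oxopropyl)pent-2-enoate | O=CCC/C(=C\CCc1ccoc1)C(=O)OC
F8 | step 2 | (1-methoxy-6-methyl-1-oxohept-5-en-2-yl)triphenylphosphonium bromide | COC(=O)C(CCC=C(C)C)[P+](c1ccccc1)(c1ccccc1)c1ccccc1.[Br-]
F9 | step 2 | methyl 6-methyl-2-(triphenylphosphoranylidene)hept-5-enoate | COC(=O)C(CCC=C(C)C)=P(c1ccccc1)(c1ccccc1)c1ccccc1
F10 | step 2 | dimethyl (2E)-6-(dimethoxyphosphoryl)-2-(4-methylpent-3-en-1-yl)hept-2-enedioate | CC(C)=CCC/C(=C\CCC(C(=O)OC)P(=O)(OC)OC)C(=O)OC
F11 | step 2 | dimethyl (2E)-6-(dimethoxyphosphoryl)-2-{2-[(2R)-3,3-dimethyloxiran-2-yl]ethyl}hept-2-enedioate | CC1(C)O[C@@H]1CC/C(=C\CCC(C(=O)OC)P(=O)(OC)OC)C(=O)OC
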